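The numbers in the tables stem from a simulated flask from invented constants; scatter was added.

A percentage point is the scatter of one reading here, so I ask which givens can bear that error. J and L are mirror images, and X turns them into D and Q over the single-handed Z.

| flask | J | L | X | Z | remark | time |
|---|---|---|---|---|---|---|
| epsilon | 10 mM | 10 mM | 0.60 equiv | 0.1 mol% | run made earlier |  |
| eta | 10 mM | 10 mM | 0.90 equiv | 0.1 mol% | run made earlier |  |
| beta | 15 mM | 15 mM | 1.2 equiv | 0.1 mol% | run made earlier |  |
| flask | 10 mM | 10 mM | 1.20 equiv | 0.1 mol% |  | 25 h |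

| run | time / h | J / % | L / % |
|---|---|---|---|
| epsilon | 3.00 | 31.0 | 42.9 |
| epsilon | 6.00 | 30.3 | 42.2 |
| epsilon | 8.00 | 30.0 | 42.5 |
| epsilon | 12.0 | 30.5 | 40.8 |
| epsilon | 15.0 | 30.7 | 42.8 |
| epsilon | 20.0 | 28.7 | 41.3 |
| eta | 1.00 | 32.8 | 43.1 |
| eta | 3.00 | 25.9 | 37.6 |
| eta | 6.00 | 21.1 | 39.0 |
| eta | 8.00 | 21.2 | 38.0 |
| eta | 12.0 | 19.4 | 36.5 |
| eta | 15.0 | 20.6 | 37.3 |
| eta | 20.0 | 22.2 | 37.4 |
| beta | 2.00 | 17.5 | 34.0 |
| beta | 5.00 | 11.5 | 29.9 |
| beta | 10.0 | 12.5 | 30.8 |
| beta | 15.0 | 12.4 | 31.2 |
| beta | 20.0 | 13.3 | 31.6 |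

(scatter of a reading: 1 percentage point)

- Z is single-handed; J and L are mirror images of each other, charged as a racemate, each of them at the stated concentration
- an excess is the difference of the two amounts in percent of their sum
- an excess is below zero if the other one leads

* part of the J and L charged together that has reacted at 25 h
* excess of D over Q in the product at 25 h
* excess of L over J among what is left of the two at 25 h

The reading time can be loose: in eta, at the flask's 10 mM of J, J moves by 1.1 percentage points from 6.00 h to 20.0 h. The mean of the beta readings from 5.00 h on leaves 24.8 % of charged J and 61.8 % of charged L. The X charge must be right: at 15.0 h, L leads J by 16.5 % in epsilon (0.60 equiv) and 28.8 % in eta (0.90 equiv). The ratio of logarithms can be looser: taking eta's instead of beta's shifts that J by 2.1 points of its charge.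

s = log10(J left) / log10(L left) = 2.89

This selectivity factor, the log10 of the part of J left over the log10 of the part of L left, is what I carry. Scaling eta's conversion by X, I reckon:

c = 55.3 %

[L]/[L]₀ = 63.1 %, [J]/[J]₀ = 26.4 %

eS = 41.0 %, eP = 33.1 %

The forecast, holding that “the plateau is set by X, not by time”, gives c 56 %, eP 33.5 % and eS 42.5 %.

The flask gives c 53.2 %, eP 34.8 % and eS 39.5 %.

    Z ⇌ G (K = 0.930, k = 0.0170 h⁻¹)
    X + Z + J → Z + D (k = 7.40 × 10⁶ M⁻² h⁻¹)
    2 X → E (k = 8.10 M⁻¹ h⁻¹)
    X + Z + L → Z + Q (k = 2.50 × 10⁶ M⁻² h⁻¹)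

The flask's log ratio of J left to L left is 2.96. In the neighbour with 2.00 equiv of X, 38 % of charged L left gives, by s, 6.14 % of charged J, and that neighbour holds 5.7 %. In the flask at 25.0 h, the half-life of J by its step is 360 d, longer than the 25 h run, and X, the limiting reagent, stands at 0.013 % of its charge, less than the 28 % left of charged J. In the flask, J stands at 14.3 % of the J and L together charged at 12.5 h and at 14.2 % at 25.0 h.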